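**Retrosynthetic overview**

1. Numbering: acid carbon C1; ring A (the 1,2-dioxane) is O(a)–O(b)–C3–C4–C5–C6, with O(b) on C3 and O(a) on C6; side chain C7–C14. Last disconnection: C2–C3, by addition of a silyl ketene acetal to the cyclic peroxycarbenium ion of a 3-methoxy-1,2-dioxane, which leads back to a 1,2-dioxan-3-ol.
2. Key disconnection: C4–C5 and O(b)–C3 of ring A together, a formal [4+2] union of a C5–C6–O–O unit (tertiary silyl peroxide with a C5 triflate and the complete side chain) with a C3–C4 unit (butanal as its RAMP-hydrazone).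
3. Enabling feature: C3 carries the ring oxygen O(b) and can be held at the aldehyde (peroxy-hemiacetal) level, so C4 is an enolisable α-carbon and C3 an electrophile for the C6 hydroperoxide. The ring methylene C5 sits next to the fully substituted C6 (no β-hydrogen) and therefore tolerates activation as a triflate.
4. Peroxide unit: from a 2,2-disubstituted oxirane by perhydrolysis with inversion. The oxirane comes from a tertiary allylic diol made by auxiliary-controlled addition of the side-chain alkenyl Grignard reagent to an α-keto ester. The side chain (C10, both alkenes) comes from kinetic resolution, Johnson–Claisen chirality transfer and alkyne carboalumination.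
5. Ring order: the oxirane (temporary, formed in step 9, opened in step 10), then ring A (step 14); no other ring is formed.

Key step: step 14

Assumption: Grignard additions to 8-phenylmenthyl α-keto esters occur on the face not shielded by the phenyl ring, and molybdenum-catalysed perhydrolysis of 2,2-disubstituted oxiranes proceeds with inversion at the tertiary carbon; the auxiliary enantiomers are chosen on that basis.

**Route**

Step 1
Reactants: 1 (E)-pent-2-enal
Product: 2 rac-(E)-hept-4-en-3-ol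
Conditions: EtMgBr, THF, −78 → 0 °C; aq. NH4Cl
Reagents that add atoms: ethylmagnesium bromide, CC[Mg]Br
Why: 1,2-addition of the hard Grignard reagent to the unhindered enal should give the racemic secondary allylic alcohol.

Step 2
Reactants: 2 rac-(E)-hept-4-en-3-ol
Product: 3 (R,E)-hept-4-en-3-ol
Conditions: Ti(OiPr)4 (cat.), L-(+)-diisopropyl tartrate, tBuOOH (0.6 equiv), 4 Å MS, CH2Cl2, −20 °C
Reagents that add atoms: none
Why: Sharpless kinetic resolution, in which the (S)-alcohol is epoxidised fast with the L-(+)-tartrate and the (R)-alcohol is recovered; this sets the centre that is later relayed to C10.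

Step 3
Reactants: 3 (R,E)-hept-4-en-3-ol
Product: 4 ethyl (R,E)-3-ethylhept-4-enoate
Conditions: MeC(OEt)3, EtCO2H (cat.), 140 °C, EtOH distilled off
Reagents that add atoms: triethyl orthoacetate, CC(OCC)(OCC)OCC
Why: Johnson–Claisen rearrangement through a chair transition state with the carbinol ethyl group equatorial should give the (E)-alkene and transfer the carbinol configuration suprafacially to the new C–C bond (R to R, the future C10).

Step 4
Reactants: 4 ethyl (R,E)-3-ethylhept-4-enoate
Product: 6 (R,E)-4-ethyloct-5-en-1-yne, via aldehyde 5 (not isolated)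
Conditions: iBu2AlH, CH2Cl2, −78 °C; then MeOH, K2CO3, dimethyl (1-diazo-2-oxopropyl)phosphonate, −78 °C → rt
Reagents that add atoms: dimethyl (1-diazo-2-oxopropyl)phosphonate, CC(=O)C(=[N+]=[N-])P(=O)(OC)OC
Why: half-reduction of the ester and Ohira–Bestmann (Seyferth–Gilbert) homologation in one flask; the stereocentre is β to the carbonyl group and cannot epimerise.

Step 5
Reactants: 6 (R,E)-4-ethyloct-5-en-1-yne
Product: 8 (1E,4R,5E)-4-ethyl-1-iodo-2-methylocta-1,5-diene, via alkenylalane 7 (not isolated)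
Conditions: AlMe3, Cp2ZrCl2 (cat.), CH2Cl2, 0 °C → rt; then I2, THF, −30 → 0 °C
Reagents that add atoms: trimethylaluminium, C[Al](C)C; iodine, II
Why: Negishi zirconium-catalysed syn-carboalumination puts methyl on the internal and aluminium on the terminal alkyne carbon, and iodinolysis with retention should give the (E)-2-methylalkenyl iodide (the C7=C8 geometry).

Step 6
Reactants: 9 (+)-8-phenylmenthol; 10 2-oxobutanoic acid
Product: 11 (1S,2R,5S)-5-methyl-2-(2-phenylpropan-2-yl)cyclohexyl 2-oxobutanoate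
Conditions: DCC, DMAP (cat.), CH2Cl2, 0 °C → rt
Reagents that add atoms: none
Why: Steglich esterification of the secondary alcohol with the α-keto acid.

Step 7
Reactants: 8 (1E,4R,5E)-4-ethyl-1-iodo-2-methylocta-1,5-diene; 11 (1S,2R,5S)-5-methyl-2-(2-phenylpropan-2-yl)cyclohexyl 2-oxobutanoate
Product: 13 (1S,2R,5S)-5-methyl-2-(2-phenylpropan-2-yl)cyclohexyl (2R,3E,6R,7E)-2,6-diethyl-2-hydroxy-4-methyldeca-3,7-dienoate, via alkenylmagnesium chloride 12 (not isolated)
Conditions: iPrMgCl·LiCl, THF, 0 °C → rt; then 11, THF, −78 °C; aq. NH4Cl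
Reagents that add atoms: none
Why: iodine–magnesium exchange with retention of alkene geometry, then chemoselective Grignard addition to the keto group of the chelated s-cis α-keto ester on the face not shielded by the phenyl ring of the auxiliary, which should set the future C6 as the (R)-carbinol.

Step 8
Reactants: 13 (1S,2R,5S)-5-methyl-2-(2-phenylpropan-2-yl)cyclohexyl (2R,3E,6R,7E)-2,6-diethyl-2-hydroxy-4-methyldeca-3,7-dienoate
Product: 14 (2R,3E,6R,7E)-2,6-diethyl-4-methyldeca-3,7-diene-1,2-diol
Conditions: LiAlH4, Et2O, 0 °C → rt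
Reagents that add atoms: none
Why: hydride reduction of the hindered ester releases the primary alcohol and the recoverable auxiliary without touching the tertiary centre or the alkenes.

Step 9
Reactants: 14 (2R,3E,6R,7E)-2,6-diethyl-4-methyldeca-3,7-diene-1,2-diol
Product: 15 (2R)-2-ethyl-2-[(1E,4R,5E)-4-ethyl-2-methylocta-1,5-dien-1-yl]oxirane
Conditions: NaH, 1-(p-toluenesulfonyl)imidazole, THF, 0 °C → rt
Reagents that add atoms: none
Why: selective sulfonylation of the primary alkoxide and intramolecular Williamson closure leave the tertiary C–O bond intact, so the configuration is retained.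

Step 10
Reactants: 15 (2R)-2-ethyl-2-[(1E,4R,5E)-4-ethyl-2-methylocta-1,5-dien-1-yl]oxirane
Product: 16 (2S,3E,6R,7E)-2,6-diethyl-2-hydroperoxy-4-methyldeca-3,7-dien-1-ol
Conditions: anhydrous H2O2 in Et2O (excess), MoO2(acac)2 (cat.), 0 °C, dark
Reagents that add atoms: hydrogen peroxide, OO
Why: molybdenum-catalysed perhydrolysis of a 2-alkyl-2-alkenyl oxirane, in which H2O2 should open the activated epoxide at the tertiary allylic carbon with inversion (borderline SN2, as known for 2-alkyl-2-vinyl oxiranes and tertiary epoxides), turning the (R)-epoxide into the (S)-hydroperoxide with the C6 configuration of the target.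

Step 11
Reactants: 16 (2S,3E,6R,7E)-2,6-diethyl-2-hydroperoxy-4-methyldeca-3,7-dien-1-ol
Product: 17 (2S,3E,6R,7E)-2-[(tert-butyldimethylsilyl)peroxy]-2,6-diethyl-4-methyldeca-3,7-dien-1-ol
Conditions: TBSCl (1.05 equiv), imidazole, CH2Cl2, −20 °C
Reagents that add atoms: tert-butyldimethylsilyl chloride, CC(C)(C)[Si](C)(C)Cl
Why: silylation of the more acidic, unhindered terminal O–H of the hydroperoxide should outpace that of the neopentyl-type primary alcohol.

Step 12
Reactants: 17 (2S,3E,6R,7E)-2-[(tert-butyldimethylsilyl)peroxy]-2,6-diethyl-4-methyldeca-3,7-dien-1-ol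
Product: 18 (2S,3E,6R,7E)-2-[(tert-butyldimethylsilyl)peroxy]-2,6-diethyl-4-methyldeca-3,7-dien-1-yl trifluoromethanesulfonate
Conditions: Tf2O, 2,6-lutidine, CH2Cl2, −78 °C; used at once
Reagents that add atoms: trifluoromethanesulfonic anhydride, O=S(=O)(OS(=O)(=O)C(F)(F)F)C(F)(F)F
Why: standard triflation of a primary alcohol; the β-carbon is fully substituted, so the triflate cannot eliminate.

Step 13
Reactants: 19 butanal; 20 RAMP, (R)-1-amino-2-(methoxymethyl)pyrrolidine
Product: 21 (E)-butanal RAMP-hydrazone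
Conditions: neat, 0 °C → rt; then Et2O, MgSO4
Reagents that add atoms: none
Why: condensation of the aldehyde with the hydrazine gives the (E)-hydrazone needed for the Enders hydrazone alkylation.

Step 14
Reactants: 21 (E)-butanal RAMP-hydrazone; 18 (2S,3E,6R,7E)-2-[(tert-butyldimethylsilyl)peroxy]-2,6-diethyl-4-methyldeca-3,7-dien-1-yl trifluoromethanesulfonate
Product: 25 (4R,6R)-4,6-diethyl-6-[(1E,4R,5E)-4-ethyl-2-methylocta-1,5-dien-1-yl]-1,2-dioxan-3-ol, via lithium azaenolate 22 (not isolated), via alkylated RAMP-hydrazone 23 (not isolated), via hydroperoxy aldehyde 24 (not isolated)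
Conditions: LiN(iPr)2, THF, 0 °C; then 18, −100 → −40 °C; then 48% aq. HF, MeCN, 0 °C → rt
Reagents that add atoms: water, O
Why: LiN(iPr)2 converts 21 into the methoxy-chelated lithium azaenolate 22, whose α-carbon displaces the primary triflate of 18 by SN2 (C4–C5 bond, hydrazone 23); aqueous HF then removes the silyl group from the peroxide and hydrolyses the protonated hydrazone, and the freed hydroperoxide of 24 adds to the aldehyde carbon (O(b)–C3 bond) to give the cyclic peroxy-hemiacetal. The closest known reaction types are the Enders SAMP/RAMP-hydrazone α-alkylation with primary sulfonates and the spontaneous cyclisation of γ-hydroperoxy aldehydes to 1,2-dioxan-3-ols. Ring A closes by 6-exo-trig attack of the hydroperoxide oxygen on the C3 carbonyl (or iminium) carbon. C4 is set by the auxiliary, the electrophile entering the azaenolate face away from the chelated pyrrolidine side arm, which for RAMP and this substituent pattern should give 4R; C6 and C10 are carried in unchanged and C3 remains an anomeric mixture that is corrected in step 16. The step needs C-alkylation at C5 in preference to attack at sulfur or at the O–O bond; the soft azaallyl anion at low temperature, the bulky tertiary silyl peroxide and the fully substituted C6 (no elimination possible) should secure this, and the 1,4-relation of OOH and CHO secures the six-membered hemiacetal.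

Step 15
Reactants: 25 (4R,6R)-4,6-diethyl-6-[(1E,4R,5E)-4-ethyl-2-methylocta-1,5-dien-1-yl]-1,2-dioxan-3-ol
Product: 26 (4R,6R)-4,6-diethyl-6-[(1E,4R,5E)-4-ethyl-2-methylocta-1,5-dien-1-yl]-3-methoxy-1,2-dioxane
Conditions: MeOH, PPTS (cat.), 4 Å MS, rt
Reagents that add atoms: methanol, CO
Why: acid-catalysed acetalisation of the peroxy-hemiacetal through the cyclic peroxycarbenium ion gives a stable peroxy acetal that can be ionised cleanly.

Step 16
Reactants: 26 (4R,6R)-4,6-diethyl-6-[(1E,4R,5E)-4-ethyl-2-methylocta-1,5-dien-1-yl]-3-methoxy-1,2-dioxane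
Product: 27 methyl 2-[(3R,4R,6R)-4,6-diethyl-6-[(1E,4R,5E)-4-ethyl-2-methylocta-1,5-dien-1-yl]-1,2-dioxan-3-yl]acetate
Conditions: 1-(tert-butyldimethylsilyloxy)-1-methoxyethene (3 equiv), Me3SiOTf (cat.), CH2Cl2, −78 °C
Reagents that add atoms: 1-(tert-butyldimethylsilyloxy)-1-methoxyethene, C=C(OC)O[Si](C)(C)C(C)(C)C
Why: ionisation of the peroxy acetal to the cyclic peroxycarbenium ion and Mukaiyama-type addition of the silyl ketene acetal; axial attack on the half-chair that keeps the C4 ethyl and the C6 alkenyl groups pseudo-equatorial should place the acetate arm cis to the C4 ethyl group (3R).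

Step 17
Reactants: 27 methyl 2-[(3R,4R,6R)-4,6-diethyl-6-[(1E,4R,5E)-4-ethyl-2-methylocta-1,5-dien-1-yl]-1,2-dioxan-3-yl]acetate
Product: 28 2-[(3R,4R,6R)-4,6-diethyl-6-[(1E,4R,5E)-4-ethyl-2-methylocta-1,5-dien-1-yl]-1,2-dioxan-3-yl]acetic acid
Conditions: LiOH·H2O, THF/H2O, 0 °C; then 1 M HCl to pH 4
Reagents that add atoms: lithium hydroxide, [Li+].[OH-]
Why: mild saponification of the methyl ester, which dialkyl peroxides of this type should survive at 0 °C, gives the target acid without touching any stereocentre.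

**Compound list**

1 | (E)-pent-2-enal | CC/C=C/C=O | starting material
2 | rac-(E)-hept-4-en-3-ol | CC/C=C/C(O)CC | intermediate
3 | (R,E)-hept-4-en-3-ol | CC/C=C/[C@H](O)CC | intermediate
4 | ethyl (R,E)-3-ethylhept-4-enoate | CC/C=C/[C@H](CC)CC(=O)OCC | intermediate
5 | (R,E)-3-ethylhept-4-enal | CC/C=C/[C@H](CC)CC=O | intermediate
6 | (R,E)-4-ethyloct-5-en-1-yne | CC/C=C/[C@H](CC)CC#C | intermediate
7 | [(1E,4R,5E)-4-ethyl-2-methylocta-1,5-dien-1-yl]dimethylalane | CC/C=C/[C@H](CC)C/C(C)=C/[Al](C)C | intermediate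
8 | (1E,4R,5E)-4-ethyl-1-iodo-2-methylocta-1,5-diene | CC/C=C/[C@H](CC)C/C(C)=C/I | intermediate
9 | (+)-8-phenylmenthol, (1S,2R,5S)-5-methyl-2-(2-phenylpropan-2-yl)cyclohexan-1-ol | O[C@H]1C[C@@H](C)CC[C@@H]1C(C)(C)c1ccccc1 | starting material
10 | 2-oxobutanoic acid | CCC(=O)C(=O)O | starting material
11 | (1S,2R,5S)-5-methyl-2-(2-phenylpropan-2-yl)cyclohexyl 2-oxobutanoate | CCC(=O)C(=O)O[C@H]1C[C@@H](C)CC[C@@H]1C(C)(C)c1ccccc1 | intermediate
12 | [(1E,4R,5E)-4-ethyl-2-methylocta-1,5-dien-1-yl]magnesium chloride | CC/C=C/[C@H](CC)C/C(C)=C/[Mg]Cl | intermediate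
13 | (1S,2R,5S)-5-methyl-2-(2-phenylpropan-2-yl)cyclohexyl (2R,3E,6R,7E)-2,6-diethyl-2-hydroxy-4-methyldeca-3,7-dienoate | CC/C=C/[C@H](CC)C/C(C)=C/[C@](O)(CC)C(=O)O[C@H]1C[C@@H](C)CC[C@@H]1C(C)(C)c1ccccc1 | intermediate
14 | (2R,3E,6R,7E)-2,6-diethyl-4-methyldeca-3,7-diene-1,2-diol | CC/C=C/[C@H](CC)C/C(C)=C/[C@](O)(CC)CO | intermediate
15 | (2R)-2-ethyl-2-[(1E,4R,5E)-4-ethyl-2-methylocta-1,5-dien-1-yl]oxirane | CC/C=C/[C@H](CC)C/C(C)=C/[C@]1(CC)CO1 | intermediate
16 | (2S,3E,6R,7E)-2,6-diethyl-2-hydroperoxy-4-methyldeca-3,7-dien-1-ol | CC/C=C/[C@H](CC)C/C(C)=C/[C@@](OO)(CC)CO | intermediate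
17 | (2S,3E,6R,7E)-2-[(tert-butyldimethylsilyl)peroxy]-2,6-diethyl-4-methyldeca-3,7-dien-1-ol | CC/C=C/[C@H](CC)C/C(C)=C/[C@@](OO[Si](C)(C)C(C)(C)C)(CC)CO | intermediate
18 | (2S,3E,6R,7E)-2-[(tert-butyldimethylsilyl)peroxy]-2,6-diethyl-4-methyldeca-3,7-dien-1-yl trifluoromethanesulfonate | CC/C=C/[C@H](CC)C/C(C)=C/[C@@](OO[Si](C)(C)C(C)(C)C)(CC)COS(=O)(=O)C(F)(F)F | intermediate
19 | butanal | CCCC=O | starting material
20 | RAMP, (R)-1-amino-2-(methoxymethyl)pyrrolidine | COC[C@H]1CCCN1N | starting material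
21 | (E)-butanal RAMP-hydrazone, (R,E)-N-butylidene-2-(methoxymethyl)pyrrolidin-1-amine | COC[C@H]1CCCN1/N=C/CCC | intermediate
22 | lithium azaenolate of 21 | COC[C@H]1CCCN1N([Li])/C=C/CC | intermediate
23 | RAMP-hydrazone of (2R,4R,5E,8R,9E)-4-[(tert-butyldimethylsilyl)peroxy]-2,4,8-triethyl-6-methyldodeca-5,9-dienal | CC/C=C/[C@H](CC)C/C(C)=C/[C@@](OO[Si](C)(C)C(C)(C)C)(CC)C[C@@H](CC)/C=N/N1CCC[C@@H]1COC | intermediate
24 | (2R,4R,5E,8R,9E)-2,4,8-triethyl-4-hydroperoxy-6-methyldodeca-5,9-dienal | CC/C=C/[C@H](CC)C/C(C)=C/[C@@](OO)(CC)C[C@@H](CC)C=O | intermediate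
25 | (4R,6R)-4,6-diethyl-6-[(1E,4R,5E)-4-ethyl-2-methylocta-1,5-dien-1-yl]-1,2-dioxan-3-ol (both C3 anomers) | CC/C=C/[C@H](CC)C/C(C)=C/[C@@]1(CC)C[C@@H](CC)C(O)OO1 | intermediate
26 | (4R,6R)-4,6-diethyl-6-[(1E,4R,5E)-4-ethyl-2-methylocta-1,5-dien-1-yl]-3-methoxy-1,2-dioxane (both C3 anomers) | CC/C=C/[C@H](CC)C/C(C)=C/[C@@]1(CC)C[C@@H](CC)C(OC)OO1 | intermediate
27 | methyl 2-[(3R,4R,6R)-4,6-diethyl-6-[(1E,4R,5E)-4-ethyl-2-methylocta-1,5-dien-1-yl]-1,2-dioxan-3-yl]acetate | CC/C=C/[C@H](CC)C/C(C)=C/[C@@]1(CC)C[C@@H](CC)[C@@H](CC(=O)OC)OO1 | intermediate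
28 | 2-[(3R,4R,6R)-4,6-diethyl-6-[(1E,4R,5E)-4-ethyl-2-methylocta-1,5-dien-1-yl]-1,2-dioxan-3-yl]acetic acid | CC/C=C/[C@H](CC)C/C(C)=C/[C@@]1(CC)C[C@@H](CC)[C@@H](CC(=O)O)OO1 | target

**Step count and risks**

Total step count: 17. Longest linear sequence: 15 steps (1–5, 7–12, 14–17).

Steps most likely to fail:

1. Step 14. What may go wrong: the SN2 displacement at the β-quaternary C5 by the α-branched azaenolate may be slow, so that attack of the azaenolate at the sulfur of the triflate or at the O–O bond takes over. The fallback makes the C4–C5 bond by carbonyl condensation and conjugate reduction instead of alkylation; it sets out from 17 and comes back at 25. Dess–Martin periodinane (NaHCO3, CH2Cl2, 0 °C) should oxidise 17 to the non-enolisable (2S,3E,6R,7E)-2-[(tert-butyldimethylsilyl)peroxy]-2,6-diethyl-4-methyldeca-3,7-dienal F1. Amine-mediated cross-aldol condensation of F1 with butanal 19 (pyrrolidine, benzoic acid, CH2Cl2) should give the (E)-2-ethyl enal F2. Metal-free transfer hydrogenation of the enal C=C (Hantzsch ester, cat. dibenzylammonium trifluoroacetate, THF) should give the saturated silylperoxy aldehyde F3 as both C2 epimers. 48% aq. HF in MeCN then frees the hydroperoxide and closes ring A to 25 and its C4 epimer F4. These are separated by chromatography, and F4 is re-equilibrated through the open-chain aldehyde with a secondary amine and recycled.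

2. Step 10. What may go wrong: ionisation of the activated tertiary allylic C–O bond ahead of peroxide delivery, with partial loss of configuration at C6 and 1,3-transposition of the hydroperoxide to C8. The fallback gives up stereospecific substitution and secures C6 by separation of rigid ring diastereomers; it sets out from 8 and comes back at 25. Grignard reagent 12, made from 8 as in step 7, is added to 1-chlorobutan-2-one (THF, −78 °C) to give the chlorohydrin F5 as both C2 epimers. K2CO3 in MeOH closes it to 15 together with its (2S)-epimer F6. Steps 10–12 on this mixture give 16, 17 and 18 together with their C2 epimers: the hydroxy hydroperoxide F7, the silyl peroxide F8 and the triflate F9. Step 14 then gives 25 and its C6 epimer, the (4R,6S)-dioxanol F10, which differ in the relation of the ring substituents and should be separable by chromatography. Any transposed hydroperoxide is removed at the stage of 16.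

3. Step 16. What may go wrong: poor facial selectivity of the ketene acetal addition at C3, or Lewis-acid ionisation of the tertiary allylic C6–O bond with opening of ring A.

**Further compounds**

F1 | step 14 | (2S,3E,6R,7E)-2-[(tert-butyldimethylsilyl)peroxy]-2,6-diethyl-4-methyldeca-3,7-dienal | CC/C=C/[C@H](CC)C/C(C)=C/[C@@](OO[Si](C)(C)C(C)(C)C)(CC)C=O
F2 | step 14 | (2E,4S,5E,8R,9E)-4-[(tert-butyldimethylsilyl)peroxy]-2,4,8-triethyl-6-methyldodeca-2,5,9-trienal | CC/C=C/[C@H](CC)C/C(C)=C/[C@@](OO[Si](C)(C)C(C)(C)C)(CC)/C=C(\CC)C=O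
F3 | step 14 | (4R,5E,8R,9E)-4-[(tert-butyldimethylsilyl)peroxy]-2,4,8-triethyl-6-methyldodeca-5,9-dienal (both C2 epimers) | CC/C=C/[C@H](CC)C/C(C)=C/[C@@](OO[Si](C)(C)C(C)(C)C)(CC)CC(CC)C=O
F4 | step 14 | (4S,6R)-4,6-diethyl-6-[(1E,4R,5E)-4-ethyl-2-methylocta-1,5-dien-1-yl]-1,2-dioxan-3-ol | CC/C=C/[C@H](CC)C/C(C)=C/[C@@]1(CC)C[C@H](CC)C(O)OO1
F5 | step 10 | (3E,6R,7E)-1-chloro-2,6-diethyl-4-methyldeca-3,7-dien-2-ol (both C2 epimers) | CC/C=C/[C@H](CC)C/C(C)=C/C(O)(CC)CCl
F6 | step 10 | (2S)-2-ethyl-2-[(1E,4R,5E)-4-ethyl-2-methylocta-1,5-dien-1-yl]oxirane | CC/C=C/[C@H](CC)C/C(C)=C/[C@@]1(CC)CO1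
F7 | step 10 | (2R,3E,6R,7E)-2,6-diethyl-2-hydroperoxy-4-methyldeca-3,7-dien-1-ol | CC/C=C/[C@H](CC)C/C(C)=C/[C@](OO)(CC)CO
F8 | step 10 | (2R,3E,6R,7E)-2-[(tert-butyldimethylsilyl)peroxy]-2,6-diethyl-4-methyldeca-3,7-dien-1-ol | CC/C=C/[C@H](CC)C/C(C)=C/[C@](OO[Si](C)(C)C(C)(C)C)(CC)CO
F9 | step 10 | (2R,3E,6R,7E)-2-[(tert-butyldimethylsilyl)peroxy]-2,6-diethyl-4-methyldeca-3,7-dien-1-yl trifluoromethanesulfonate | CC/C=C/[C@H](CC)C/C(C)=C/[C@](OO[Si](C)(C)C(C)(C)C)(CC)COS(=O)(=O)C(F)(F)F
F10 | step 10 | (4R,6S)-4,6-diethyl-6-[(1E,4R,5E)-4-ethyl-2-methylocta-1,5-dien-1-yl]-1,2-dioxan-3-ol | CC/C=C/[C@H](CC)C/C(C)=C/[C@]1(CC)C[C@@H](CC)C(O)OO1
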